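**Retrosynthetic overview**

1. Labels: ring A a1 OMe, a2 H, a3 Me, a4 C(=O)O, a5 O‑aryl, a6 OH; ring B b1 O‑aryl, b2 O‑acyl, b3 Me, b4 OH, b5 lactone C=O, b6 lactol CH(OH). The strategy rests on the five‑membered lactol–lactone ring on b5/b6: its hemiacetal carbon (on b6) is labile, but it is the oxygen‑inserted form of the carbinol carbon of a fused cyclobutenone, which cannot epimerise.
2. 28 ⇐ hydrogenolysis of tribenzyl acetal 27 ⇐ Baeyer–Villiger ring expansion (C(=O)–CH(OBn) → C(=O)–O–CH(OBn)) of the depsidone‑fused (S)‑2‑benzyloxybenzocyclobutenone 25.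
3. 25 ⇐ ketal 24 ⇐ seven‑membered ring by Ullmann C–O closure (a5–O–b1) of depside 23 ⇐ ester (a4–CO–O–b2) from acid 6 and iodophenol 20.
4. 20 ⇐ (S)‑carbinol by asymmetric transfer hydrogenation of the benzocyclobutenedione monoketal 16 ⇐ aryne/ketene silyl acetal [2+2] on bromide 10 (from 2‑methylresorcinol); 6 ⇐ 3,4,5‑trimethoxytoluene.
5. Ring order: four‑membered ring (step 10), seven‑membered depsidone ring (step 19), five‑membered lactone by ring expansion (step 21).

Key step: step 21

Assumption: the lactol carbon of 28 is a hemiacetal that can epimerise through the ring‑opened 2‑formylbenzoic acid, so its configuration is set from a stable carbinol, released only in the last step under neutral aprotic conditions, and 28 is to be kept cold and free of acid and base.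

**Route**

Step 1
Reactants: 1 3,4,5‑trimethoxytoluene
Product: 2 2,3,4‑trimethoxy‑6‑methylbenzaldehyde
Conditions: POCl3, DMF, 0 → 80 °C; then H2O
Reagents that add atoms: N,N‑dimethylformamide CN(C)C=O; water O
Why: Vilsmeier–Haack formylation of the electron‑rich arene at one of its two equivalent open positions, ortho to a methoxy group, should give the aldehyde.

Step 2
Reactants: 2 2,3,4‑trimethoxy‑6‑methylbenzaldehyde
Product: 3 2,3‑dihydroxy‑4‑methoxy‑6‑methylbenzaldehyde
Conditions: BCl3 (2.5 equiv), CH2Cl2, 0 → 20 °C; then H2O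
Reagents that add atoms: none
Why: Chelation‑directed Lewis‑acid ether cleavage: BCl3 bound to the aldehyde oxygen cleaves the ortho methyl ether and then, through the cyclic aryloxyboron chelate, the neighbouring one, while the para methoxy group has no such assistance.

Step 3
Reactants: 3 2,3‑dihydroxy‑4‑methoxy‑6‑methylbenzaldehyde
Product: 4 3‑(benzyloxy)‑2‑hydroxy‑4‑methoxy‑6‑methylbenzaldehyde
Conditions: NaH (2.1 equiv), THF–DMSO, 0 → 20 °C; BnBr (1.0 equiv); then aq. HCl
Reagents that add atoms: benzyl bromide BrCc1ccccc1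
Why: Williamson etherification of the dianion, in which the phenoxide not conjugated to the aldehyde (on C3) is the more nucleophilic, so one equivalent of benzyl bromide should alkylate there only.

Step 4
Reactants: 4 3‑(benzyloxy)‑2‑hydroxy‑4‑methoxy‑6‑methylbenzaldehyde
Product: 5 2‑(benzyloxy)‑6‑formyl‑3‑methoxy‑5‑methylphenyl acetate
Conditions: Ac2O, Et3N, DMAP (cat.), CH2Cl2, 20 °C
Reagents that add atoms: acetic anhydride CC(=O)OC(C)=O
Why: DMAP‑catalysed O‑acetylation masks the remaining hydrogen‑bonded phenol so that the acid can later be activated as its chloride without self‑acylation.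

Step 5
Reactants: 5 2‑(benzyloxy)‑6‑formyl‑3‑methoxy‑5‑methylphenyl acetate
Product: 6 2‑acetoxy‑3‑(benzyloxy)‑4‑methoxy‑6‑methylbenzoic acid
Conditions: NaClO2, NaH2PO4, 2‑methyl‑2‑butene, t‑BuOH–H2O, 20 °C
Reagents that add atoms: sodium chlorite [Na+].[O-]Cl=O
Why: Pinnick oxidation converts the hindered aldehyde to the acid at mildly acidic pH without touching the aryl acetate, the benzyl ether or the arene, the alkene scavenging hypochlorous acid.

Step 6
Reactants: 7 2‑methylresorcinol
Product: 8 4‑bromo‑2‑methylbenzene‑1,3‑diol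
Conditions: NBS (1.0 equiv), CH2Cl2–THF, −78 → 0 °C
Reagents that add atoms: N‑bromosuccinimide O=C1CCC(=O)N1Br
Why: Electrophilic aromatic bromination of the symmetric resorcinol with one equivalent of NBS at low temperature should stop at the monobromide, ortho to one hydroxyl and para to the other.

Step 7
Reactants: 8 4‑bromo‑2‑methylbenzene‑1,3‑diol
Product: 9 6‑bromo‑2‑methyl‑3‑[(triisopropylsilyl)oxy]phenol
Conditions: TIPSCl (1.0 equiv), imidazole, CH2Cl2, −20 → 0 °C
Reagents that add atoms: chlorotriisopropylsilane CC(C)[Si](Cl)(C(C)C)C(C)C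
Why: Steric differentiation in phenol silylation: the bulky chlorosilane should take the hydroxyl para to bromine, which has one ortho substituent, and leave the one flanked by bromine and methyl.

Step 8
Reactants: 9 6‑bromo‑2‑methyl‑3‑[(triisopropylsilyl)oxy]phenol
Product: 10 2‑(benzyloxy)‑1‑bromo‑3‑methyl‑4‑[(triisopropylsilyl)oxy]benzene
Conditions: BnBr, K2CO3, acetone, 50 °C
Reagents that add atoms: benzyl bromide BrCc1ccccc1
Why: Williamson benzylation of the remaining, more acidic phenol with carbonate in an aprotic solvent, in which the aryl triisopropylsilyl ether is stable.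

Step 9
Reactants: 11 methyl 2‑[(tert‑butyldimethylsilyl)oxy]acetate
Product: 12 (Z)‑1‑methoxy‑1,2‑bis[(tert‑butyldimethylsilyl)oxy]ethene
Conditions: LDA, THF, −78 °C; TBSCl, DMPU, −78 → 20 °C
Reagents that add atoms: tert‑butylchlorodimethylsilane CC(C)(C)[Si](C)(C)Cl
Why: Kinetic ester enolisation and O‑silylation give the ketene silyl acetal; its double‑bond geometry is of no consequence because both carbons lose their configuration later.

Step 10
Reactants: 10 2‑(benzyloxy)‑1‑bromo‑3‑methyl‑4‑[(triisopropylsilyl)oxy]benzene; 12 (Z)‑1‑methoxy‑1,2‑bis[(tert‑butyldimethylsilyl)oxy]ethene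
Product: 14 5‑(benzyloxy)‑7,8‑bis[(tert‑butyldimethylsilyl)oxy]‑7‑methoxy‑4‑methyl‑3‑[(triisopropylsilyl)oxy]bicyclo[4.2.0]octa‑1,3,5‑triene (racemic diastereomer mixture), via 3‑(benzyloxy)‑4‑methyl‑5‑(triisopropylsilyloxy)benzyne 13 (not isolated)
Conditions: LiTMP (from TMP and n‑BuLi, 2.5 equiv) added to 10 and 12 (3 equiv), THF, −78 → −20 °C
Reagents that add atoms: none
Why: LiTMP removes the proton ortho to bromine, LiBr is lost, and the 3‑alkoxybenzyne undergoes the known stepwise [2+2] cycloaddition with the ketene silyl acetal, whose nucleophilic CH carbon attacks the aryne carbon meta to the benzyloxy group (b6) so that the ketal carbon closes on b5; both new stereocentres are erased later.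

Step 11
Reactants: 14 silyl ketal cycloadduct
Product: 15 (±)‑5‑(benzyloxy)‑7,7‑dimethoxy‑4‑methyl‑3‑[(triisopropylsilyl)oxy]bicyclo[4.2.0]octa‑1,3,5‑trien‑8‑ol
Conditions: HCl (cat., anhydrous, in MeOH), MeOH–HC(OMe)3, 0 → 20 °C
Reagents that add atoms: methanol CO
Why: Acid‑catalysed transketalisation exchanges the silyl methyl ketal for the dimethyl ketal through the aryl‑stabilised oxocarbenium ion and solvolyses the secondary alkyl silyl ether, while the aryl triisopropylsilyl ether is stable to acid and the orthoformate keeps water out.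

Step 12
Reactants: 15 racemic hydroxy ketal
Product: 16 5‑(benzyloxy)‑7,7‑dimethoxy‑4‑methyl‑3‑[(triisopropylsilyl)oxy]bicyclo[4.2.0]octa‑1,3,5‑trien‑8‑one
Conditions: Dess–Martin periodinane, pyridine, CH2Cl2, 0 → 20 °C
Reagents that add atoms: none
Why: Dess–Martin oxidation of the secondary benzocyclobutenol under non‑basic conditions gives the benzocyclobutenedione monoketal and removes the racemic centre.

Step 13
Reactants: 16 benzocyclobutenedione monoketal
Product: 17 (8S)‑5‑(benzyloxy)‑7,7‑dimethoxy‑4‑methyl‑3‑[(triisopropylsilyl)oxy]bicyclo[4.2.0]octa‑1,3,5‑trien‑8‑ol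
Conditions: RuCl(p‑cymene)[(R,R)‑TsDPEN] (2 mol%), HCO2H–Et3N (5:2), CH2Cl2, 20 °C
Reagents that add atoms: none
Why: Noyori–Ikariya asymmetric transfer hydrogenation, in which the fused arene is the group held by the CH/π contact with the cymene ligand, so that by analogy with 1‑indanone and benzil the (R,R)‑ligand should give the (S)‑carbinol (the spatial analogue of (R)‑1‑phenylethanol); the sense is to be confirmed on the Mosher esters and the antipodal ligand used if it is reversed.

Step 14
Reactants: 17 (S)‑hydroxy ketal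
Product: 18 (8S)‑5,8‑bis(benzyloxy)‑7,7‑dimethoxy‑4‑methyl‑3‑[(triisopropylsilyl)oxy]bicyclo[4.2.0]octa‑1,3,5‑triene
Conditions: benzyl 2,2,2‑trichloroacetimidate, TfOH (cat.), CH2Cl2–cyclohexane, 0 °C
Reagents that add atoms: benzyl 2,2,2‑trichloroacetimidate N=C(OCc1ccccc1)C(Cl)(Cl)Cl
Why: Acid‑catalysed O‑benzylation with the trichloroacetimidate avoids the alkoxide, which would open the benzocyclobutenol ring, and leaves the C–O bond at the stereocentre untouched (retention).

Step 15
Reactants: 18 (S)‑benzyl ether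
Product: 19 (8S)‑5,8‑bis(benzyloxy)‑7,7‑dimethoxy‑4‑methylbicyclo[4.2.0]octa‑1,3,5‑trien‑3‑ol
Conditions: TBAF, AcOH (1:1), THF, 0 → 20 °C
Reagents that add atoms: none
Why: Buffered fluoride desilylation cleaves the aryl silyl ether, the ketal and the benzyl ethers being inert.

Step 16
Reactants: 19 ring B phenol
Product: 20 (8S)‑5,8‑bis(benzyloxy)‑2‑iodo‑7,7‑dimethoxy‑4‑methylbicyclo[4.2.0]octa‑1,3,5‑trien‑3‑ol
Conditions: NIS (1.05 equiv), MeCN, 0 °C
Reagents that add atoms: N‑iodosuccinimide O=C1CCC(=O)N1I
Why: Electrophilic aromatic iodination at the only free position of the phenol ring (b1), ortho to the hydroxyl and para to the benzyloxy group.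

Step 17
Reactants: 6 2‑acetoxy‑3‑(benzyloxy)‑4‑methoxy‑6‑methylbenzoic acid; 20 ring B iodophenol
Product: 22 depside acetate: the b2 aryl ester of 2‑acetoxy‑3‑(benzyloxy)‑4‑methoxy‑6‑methylbenzoic acid with iodophenol 20, via aroyl chloride 21 (not isolated)
Conditions: 6, (COCl)2, DMF (cat.), CH2Cl2, 0 → 20 °C, evaporate; 20, NaH, THF, 0 °C, then 21, 0 → 40 °C
Reagents that add atoms: none
Why: Acylation of the sodium phenoxide by the aroyl chloride (esterification through the acid chloride) should overcome the double ortho substitution of both partners, the acetate keeping the ring A phenol from self‑acylation.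

Step 18
Reactants: 22 depside acetate
Product: 23 depside phenol: the b2 aryl ester of 3‑(benzyloxy)‑2‑hydroxy‑4‑methoxy‑6‑methylbenzoic acid with iodophenol 20
Conditions: N2H4·H2O (1.2 equiv), THF–MeOH, 0 °C
Reagents that add atoms: none
Why: Chemoselective hydrazinolysis removes the aryl acetate, the benzoate that is ortho,ortho′‑disubstituted on both sides being far slower to react.

Step 19
Reactants: 23 depside phenol
Product: 24 tribenzyl depsidone dimethyl ketal (seven‑membered dibenzodioxepinone ring closed; ring B fused at b5/b6 to the four‑membered ring with C(OMe)2 on b5 and (S)‑CH(OBn) on b6)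
Conditions: CuI (20 mol%), picolinic acid (40 mol%), K3PO4, DMSO, 90 °C
Reagents that add atoms: none
Why: Intramolecular Ullmann diaryl ether synthesis with monovalent copper and the picolinic acid ligand used for hindered partners: the ring A phenoxide displaces iodide at b1 and closes the seven‑membered ring, and the ketal, ester and benzyl ethers tolerate the base.

Step 20
Reactants: 24 tribenzyl depsidone dimethyl ketal
Product: 25 depsidone‑fused (S)‑2‑benzyloxybenzocyclobutenone (C=O on b5 and (S)‑CH(OBn) on b6)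
Conditions: aq. HCl (2 M), THF, 45 °C
Reagents that add atoms: water O
Why: Acid hydrolysis of the dimethyl ketal releases the strained ketone, and the adjacent stereocentre cannot epimerise because enolisation would give a benzocyclobutadiene.

Step 21
Reactants: 25 depsidone‑fused (S)‑2‑benzyloxybenzocyclobutenone
Product: 27 tribenzyl‑protected target with the (R)‑3‑benzyloxyphthalide ring on b5/b6, via Criegee adduct 26 (not isolated)
Conditions: mCPBA (1.5 equiv), NaHCO3 (solid buffer), CH2Cl2, 0 → 20 °C
Reagents that add atoms: 3‑chloroperoxybenzoic acid OOC(=O)c1cccc(Cl)c1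
Why: The peracid adds to the strained, non‑enolisable carbonyl on b5 to give Criegee adduct 26, and the antiperiplanar C–CH(OBn) bond then shifts to the peroxide oxygen with loss of 3‑chlorobenzoate, a Baeyer–Villiger oxidation of the kind known for benzocyclobutenones (to phthalides) and for α‑alkoxy ketones (to acyl acetals). The five‑membered lactone arises by one‑atom ring expansion of the four‑membered ring (1,2‑shift of carbon to oxygen, driven by release of ring strain) and not by cyclisation of an open chain; the acyl–O and O–CH bonds are the two new skeletal bonds. The new acetal stereocentre is the old carbinol carbon: the shift is suprafacial and goes with retention, so the (S)‑carbinol set in step 13 becomes the (R)‑acetal (same spatial arrangement, changed priorities). The step needs migration of the benzyloxy‑bearing carbon in preference to the aryl carbon b5, which should be secured by lone‑pair donation from the ether oxygen, by benzylic stabilisation of the migrating carbon and by the strain that a bridged aryl shift would impose on the fused four‑membered ring. It also needs the peracid to spare the alkoxy arenes and the acid by‑product to spare the benzyl acetal, hence the low temperature, the small excess of oxidant and the buffer.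

Step 22
Reactants: 27 tribenzyl‑protected target
Product: 28 CNP0211607.1, the (R)‑lactol
Conditions: H2 (1 atm), 10% Pd/C, EtOAc, 20 °C; filter and concentrate cold
Reagents that add atoms: none
Why: Hydrogenolysis cleaves the three O–CH2Ph bonds (two aryl ethers and the acetal ether) and not the C–O bonds at the stereocentre, so the (R)‑lactol should be released with its configuration, the neutral aprotic medium and short contact time keeping ring–chain tautomerism and aldehyde reduction from intervening.

**Compound list**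

1 | 3,4,5‑trimethoxytoluene | COc1cc(C)cc(OC)c1OC | starting material
2 | 2,3,4‑trimethoxy‑6‑methylbenzaldehyde | COc1cc(C)c(C=O)c(OC)c1OC | intermediate
3 | 2,3‑dihydroxy‑4‑methoxy‑6‑methylbenzaldehyde | COc1cc(C)c(C=O)c(O)c1O | intermediate
4 | 3‑(benzyloxy)‑2‑hydroxy‑4‑methoxy‑6‑methylbenzaldehyde | COc1cc(C)c(C=O)c(O)c1OCc1ccccc1 | intermediate
5 | 2‑(benzyloxy)‑6‑formyl‑3‑methoxy‑5‑methylphenyl acetate | COc1cc(C)c(C=O)c(OC(C)=O)c1OCc1ccccc1 | intermediate
6 | 2‑acetoxy‑3‑(benzyloxy)‑4‑methoxy‑6‑methylbenzoic acid | COc1cc(C)c(C(=O)O)c(OC(C)=O)c1OCc1ccccc1 | intermediate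
7 | 2‑methylresorcinol | Cc1c(O)cccc1O | starting material
8 | 4‑bromo‑2‑methylbenzene‑1,3‑diol | Cc1c(O)ccc(Br)c1O | intermediate
9 | 6‑bromo‑2‑methyl‑3‑[(triisopropylsilyl)oxy]phenol | Cc1c(O[Si](C(C)C)(C(C)C)C(C)C)ccc(Br)c1O | intermediate
10 | 2‑(benzyloxy)‑1‑bromo‑3‑methyl‑4‑[(triisopropylsilyl)oxy]benzene | Cc1c(O[Si](C(C)C)(C(C)C)C(C)C)ccc(Br)c1OCc1ccccc1 | intermediate
11 | methyl 2‑[(tert‑butyldimethylsilyl)oxy]acetate | COC(=O)CO[Si](C)(C)C(C)(C)C | starting material
12 | (Z)‑1‑methoxy‑1,2‑bis[(tert‑butyldimethylsilyl)oxy]ethene | CO/C(O[Si](C)(C)C(C)(C)C)=C/O[Si](C)(C)C(C)(C)C | intermediate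
13 | 3‑(benzyloxy)‑4‑methyl‑5‑(triisopropylsilyloxy)benzyne (forms and reacts in the flask) | CC1=C(OCc2ccccc2)C#CC=C1O[Si](C(C)C)(C(C)C)C(C)C | intermediate
14 | 5‑(benzyloxy)‑7,8‑bis[(tert‑butyldimethylsilyl)oxy]‑7‑methoxy‑4‑methyl‑3‑[(triisopropylsilyl)oxy]bicyclo[4.2.0]octa‑1,3,5‑triene (racemic diastereomer mixture) | Cc1c(O[Si](C(C)C)(C(C)C)C(C)C)cc2c(c1OCc1ccccc1)C(OC)(O[Si](C)(C)C(C)(C)C)C2O[Si](C)(C)C(C)(C)C | intermediate
15 | (±)‑5‑(benzyloxy)‑7,7‑dimethoxy‑4‑methyl‑3‑[(triisopropylsilyl)oxy]bicyclo[4.2.0]octa‑1,3,5‑trien‑8‑ol | Cc1c(O[Si](C(C)C)(C(C)C)C(C)C)cc2c(c1OCc1ccccc1)C(OC)(OC)C2O | intermediate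
16 | 5‑(benzyloxy)‑7,7‑dimethoxy‑4‑methyl‑3‑[(triisopropylsilyl)oxy]bicyclo[4.2.0]octa‑1,3,5‑trien‑8‑one | Cc1c(O[Si](C(C)C)(C(C)C)C(C)C)cc2c(c1OCc1ccccc1)C(OC)(OC)C2=O | intermediate
17 | (8S)‑5‑(benzyloxy)‑7,7‑dimethoxy‑4‑methyl‑3‑[(triisopropylsilyl)oxy]bicyclo[4.2.0]octa‑1,3,5‑trien‑8‑ol | Cc1c(O[Si](C(C)C)(C(C)C)C(C)C)cc2c(c1OCc1ccccc1)C(OC)(OC)[C@H]2O | intermediate
18 | (8S)‑5,8‑bis(benzyloxy)‑7,7‑dimethoxy‑4‑methyl‑3‑[(triisopropylsilyl)oxy]bicyclo[4.2.0]octa‑1,3,5‑triene | Cc1c(O[Si](C(C)C)(C(C)C)C(C)C)cc2c(c1OCc1ccccc1)C(OC)(OC)[C@H]2OCc1ccccc1 | intermediate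
19 | (8S)‑5,8‑bis(benzyloxy)‑7,7‑dimethoxy‑4‑methylbicyclo[4.2.0]octa‑1,3,5‑trien‑3‑ol | Cc1c(O)cc2c(c1OCc1ccccc1)C(OC)(OC)[C@H]2OCc1ccccc1 | intermediate
20 | (8S)‑5,8‑bis(benzyloxy)‑2‑iodo‑7,7‑dimethoxy‑4‑methylbicyclo[4.2.0]octa‑1,3,5‑trien‑3‑ol | Cc1c(O)c(I)c2c(c1OCc1ccccc1)C(OC)(OC)[C@H]2OCc1ccccc1 | intermediate
21 | 2‑acetoxy‑3‑(benzyloxy)‑4‑methoxy‑6‑methylbenzoyl chloride (forms and reacts in the flask) | COc1cc(C)c(C(Cl)=O)c(OC(C)=O)c1OCc1ccccc1 | intermediate
22 | depside acetate: (8S)‑5,8‑bis(benzyloxy)‑2‑iodo‑7,7‑dimethoxy‑4‑methylbicyclo[4.2.0]octa‑1,3,5‑trien‑3‑yl 2‑acetoxy‑3‑(benzyloxy)‑4‑methoxy‑6‑methylbenzoate | COc1cc(C)c(C(=O)Oc2c(C)c(OCc3ccccc3)c3c(c2I)[C@H](OCc2ccccc2)C3(OC)OC)c(OC(C)=O)c1OCc1ccccc1 | intermediate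
23 | depside phenol: the same aryl ester of 3‑(benzyloxy)‑2‑hydroxy‑4‑methoxy‑6‑methylbenzoic acid | COc1cc(C)c(C(=O)Oc2c(C)c(OCc3ccccc3)c3c(c2I)[C@H](OCc2ccccc2)C3(OC)OC)c(O)c1OCc1ccccc1 | intermediate
24 | tribenzyl depsidone dimethyl ketal (C(OMe)2 on b5, (S)‑CH(OBn) on b6) | COc1cc(C)c2c(c1OCc1ccccc1)Oc1c(c(C)c(OCc3ccccc3)c3c1[C@H](OCc1ccccc1)C3(OC)OC)OC2=O | intermediate
25 | depsidone‑fused (S)‑2‑benzyloxybenzocyclobutenone (C=O on b5) | COc1cc(C)c2c(c1OCc1ccccc1)Oc1c(c(C)c(OCc3ccccc3)c3c1[C@H](OCc1ccccc1)C3=O)OC2=O | intermediate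
26 | Criegee adduct of 25 with the peracid, hemiketal carbon undefined (forms and reacts in the flask) | COc1cc(C)c2c(c1OCc1ccccc1)Oc1c(c(C)c(OCc3ccccc3)c3c1[C@H](OCc1ccccc1)C3(O)OOC(=O)c1cccc(Cl)c1)OC2=O | intermediate
27 | tribenzyl‑protected target, (R)‑3‑benzyloxyphthalide on ring B | COc1cc(C)c2c(c1OCc1ccccc1)Oc1c(c(C)c(OCc3ccccc3)c3c1[C@H](OCc1ccccc1)OC3=O)OC2=O | intermediate
28 | CNP0211607.1, (R)‑lactol | COc1cc(C)c2c(c1O)Oc1c(c(C)c(O)c3c1[C@H](O)OC3=O)OC2=O | target

**Step count and risks**

Total: 22 steps. Longest linear sequence: 16 steps (steps 6–8 and 10–22, from 2‑methylresorcinol).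

Steps most likely to fail:

1. Step 21 (ring expansion). The aryl carbon b5, activated by the ortho benzyloxy group, may compete in the migration. The adduct may also form slowly at the hindered carbonyl, so that the acid by‑product ionises the benzyl acetal or the peracid attacks the rings. Fallback: the order of the last three operations is inverted, so that the ring expansion is done on the free hydroxy ketone. Setting out from 24, hydrogenolysis (H2, 10% Pd/C, EtOAc) removes the three benzyl groups and should give the triol ketal F1, the ketal and the carbinol C–O bond being stable. Aqueous acid (2 M HCl, THF) then releases the (S)‑2‑hydroxybenzocyclobutenone with two free phenols F2, and buffered mCPBA at −20 °C expands F2 directly to 28, where the fallback comes back to the route. The free hydroxyl makes the migrating carbon a better donor and the carbonyl is less hindered. No acid‑labile benzyl acetal is formed, and no lactol meets a hydrogenation catalyst.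

2. Step 10 (aryne cycloaddition). Deprotonation ortho to bromine may be too slow against attack of the amide on the ketene silyl acetal or metalation at the benzylic ether, so that the aryne is formed inefficiently or is captured by the amide. Fallback: the aryne is released by halogen–lithium exchange instead of by deprotonation in the presence of the trap. Setting out from 10, magnesiation ortho to bromine with TMPMgCl·LiCl (THF, 0 °C; the aryl magnesium does not eliminate) and quenching with iodine should give 2‑(benzyloxy)‑1‑bromo‑6‑iodo‑3‑methyl‑4‑[(triisopropylsilyl)oxy]benzene F3. n‑BuLi at −78 °C in the presence of 12 then exchanges iodine, LiBr is lost, and the same aryne 13 is trapped to give 14, where the fallback comes back to the route.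

3. Step 11 (acid methanolysis). The silyl ketal may hydrolyse to the ketone, the secondary silyl ether may be cleaved incompletely, or the aryl silyl ether may be lost, giving mixtures. Fallback: the carbinol is set on the diketone and the ketal is introduced afterwards. Setting out from 14, aqueous HF in MeCN removes both tert‑butyldimethylsilyl groups and should give the racemic 2‑hydroxybenzocyclobutenone F4 (C=O on b5). Dess–Martin oxidation gives the benzocyclobutenedione F5. Transfer hydrogenation with the catalyst of step 13 should reduce only the carbonyl on b6, because the one on b5 is deactivated as a vinylogous ester by the ortho benzyloxy and para silyloxy groups, and give the (S)‑hydroxy ketone F6. Ketalisation (HC(OMe)3, MeOH, cat. TsOH) of the strained carbonyl then gives 17, where the fallback comes back to the route.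

**Further compounds**

F1 | step 21 | triol dimethyl ketal: 24 without its three benzyl groups | COc1cc(C)c2c(c1O)Oc1c(c(C)c(O)c3c1[C@H](O)C3(OC)OC)OC2=O
F2 | step 21 | depsidone‑fused (S)‑2‑hydroxybenzocyclobutenone with free phenols on a6 and b4 | COc1cc(C)c2c(c1O)Oc1c(c(C)c(O)c3c1[C@H](O)C3=O)OC2=O
F3 | step 10 | 2‑(benzyloxy)‑1‑bromo‑6‑iodo‑3‑methyl‑4‑[(triisopropylsilyl)oxy]benzene | Cc1c(O[Si](C(C)C)(C(C)C)C(C)C)cc(I)c(Br)c1OCc1ccccc1
F4 | step 11 | (±)‑5‑(benzyloxy)‑8‑hydroxy‑4‑methyl‑3‑[(triisopropylsilyl)oxy]bicyclo[4.2.0]octa‑1,3,5‑trien‑7‑one | Cc1c(O[Si](C(C)C)(C(C)C)C(C)C)cc2c(c1OCc1ccccc1)C(=O)C2O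
F5 | step 11 | 5‑(benzyloxy)‑4‑methyl‑3‑[(triisopropylsilyl)oxy]bicyclo[4.2.0]octa‑1,3,5‑triene‑7,8‑dione | Cc1c(O[Si](C(C)C)(C(C)C)C(C)C)cc2c(c1OCc1ccccc1)C(=O)C2=O
F6 | step 11 | (8S)‑5‑(benzyloxy)‑8‑hydroxy‑4‑methyl‑3‑[(triisopropylsilyl)oxy]bicyclo[4.2.0]octa‑1,3,5‑trien‑7‑one | Cc1c(O[Si](C(C)C)(C(C)C)C(C)C)cc2c(c1OCc1ccccc1)C(=O)[C@H]2O
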